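**The teal run.** In the teal run, the target climbs from 0.6% at 30.0 min to 3.6% at 60.0 min and 6.8% at 90.0 min. Counted as concentration, those two stretches give 1.00 mM min⁻¹ and 1.07 mM min⁻¹, which are close. Taking the whole span gives 1.03 mM min⁻¹, a reading with the scatter in it that I call the steady rate of target formation after the lag. The average before 30.0 min was 0.200 mM min⁻¹, slower, so the run opens with a lag (an induction period).

common to all: gas phase 200 mM (held)

| run | solid substrate | remark | time |
|---|---|---|---|
| teal | 1 M | the very flask that is asked about, followed so far |  |
| flask | 1.0 M |  | 3.0 h |

teal run (percent of the solid substrate charged)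

| time / min | target / % |
|---|---|
| 6.00 | 0 |
| 20.0 | 0.8 |
| 30.0 | 0.6 |
| 50.0 | 3.1 |
| 60.0 | 3.6 |
| 90.0 | 6.8 |

(each reading ± 0.5 percentage points)

- as a solid, counted per litre of solution: solid substrate
- at the start none of the gas phase is in solution
- at the start none of the solid substrate is in solution

- amount of target at 3.0 h, in percent of the solid substrate charged
- concentration of dissolved gas in solution at 3.0 h, in percent of saturation

**The line.** A constant rate integrates to a straight line: target equals the steady rate times the time after the lag. Running that line back to zero puts the lag at 24.2 min. My own reckoning for the teal flask at 3.0 h is then 16.1%. The scatter of the two readings, stretched over that distance, gives it a spread of 1.5 percentage points. The readings show no dissolved gas, so I reckon nothing for it here.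

**The forecast.** It says 18% (14% to 27%), higher than my line: “I lean slightly above linear”. For the gas it says 90% (72% to 98%).

**The flask.** The teal flask gives 14.4% of target and 99.7% of saturation, with the target 1.7 points below the line.

    gas phase ⇌ dissolved gas, rate k1*(csat - [dissolved gas]) (kL = 1.20 min⁻¹)
    starting material + dissolved gas ⇌ target (K = 2.00 L mol⁻¹, k = 0.0450 L mol⁻¹ min⁻¹)
    starting material → side product (k = 2.20 × 10⁻⁴ min⁻¹)
    solid substrate ⇌ starting material, rate k4*(cs4 - [starting material]) while solid is left; crystals form when [starting material] > cs4 (solubility = 0.980 M, k = 0.00460 min⁻¹)

**The gas.** The steady rate read from the teal run, 1.03 mM min⁻¹, stands against a transfer term, the coefficient times saturation, of 240 mM min⁻¹, and is hardly any of it. If gas uptake just matches that steady rate, their ratio puts the gap below saturation at 0.429%, and the teal flask's gap at 3.0 h is 0.300%. Read at 2.0 h, the same flask has 9.44% of target where the line gives 9.90%.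

(The runs stem from a simulated flask from invented constants.)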